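Take the leftover first, since you want a quick number for the flask and suspect that quick exchange ends in pure left-handed product: the flask's charge is the geometric middle of the amber and ochre runs, so interpolate the logarithm of the fraction left in each run to 2.0 min, which lies 57.3 % of the way between their last two readings, then take the geometric mean, and expect 13.3 % unreacted, so 86.7 % of the charge as product.

| setting | amber | ochre | flask |
|---|---|---|---|
| left-handed substrate | 0.0055 M | 0.022 M | 0.011 M |
| right-handed substrate | 0.0055 M | 0.022 M | 0.011 M |
| coupling partner | 2 equiv | 2 equiv | 2.00 equiv |
| precatalyst | 0.1 mol% | 0.1 mol% | 0.1 mol% |
| remark | run made earlier | run made earlier |  |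
| time |  |  | 2.0 min |

- amber (time / min: left-handed product / %, right-handed product / %): 0.200: 13.4, 0.1; 0.333: 25.2, 1.2; 0.500: 35.2, 2.1; 0.833: 46.6, 4.7; 1.33: 54.9, 10.1; 2.50: 58.8, 21.0
- ochre (time / min: left-handed product / %, right-handed product / %): 0.200: 51.3, 1.9; 0.333: 56.5, 5.1; 0.500: 60.5, 7.4; 0.833: 65.7, 12.4; 1.33: 68.2, 18.7; 2.50: 65.2, 30.5

(readings scatter by 0.3 percentage points)

- left-handed product and right-handed product together, in percent of the left-handed substrate and right-handed substrate charged together, at 2.0 min
- excess of left-handed product over right-handed product in the product at 2.0 min
- whether the exchange between left-handed substrate and right-handed substrate keeps pace with the reaction: how far the product's excess at 2.0 min gets from its value without exchange to its value with instant exchange (above 80 % keeps pace, below 20 % hardly takes part, else lags behind)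

- catalyst is single-handed; left-handed substrate and right-handed substrate are mirror images of each other, charged as a racemate, each of them at the stated concentration
- an excess is the difference of the two amounts in percent of their sum
- an excess is below zero if the other one leads

Treat the excess as a fraction left too, for in the ochre run the left-handed product falls from 68.2 % to 65.2 % while the right-handed product climbs, which reads as racemisation of the product. Count that climb as inversion, each event moving the difference by two, and get the decay constant of the excess, its first-order loss per minute, 0.479 /min. The ochre run passes half of the charge at 0.200 min and the amber run half at 0.833 min, so date the flask's product at their geometric mean, 0.408 min; it then keeps 46.6 % of its excess, the instant-exchange mark. Put the no-exchange mark somewhere below that, as my own assumption and without a figure: right-handed substrate left unexchanged feeds right-handed product into the same decaying excess. Interpolating the excess likewise gives 49.5 %, which stands above the instant-exchange mark, so with any lower no-exchange mark the way is past 80 %, and I say it keeps pace.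

The forecast, 85 %, 49 % and lags behind, differs from me on the pace and on the instant-exchange mark: “With instant exchange, selectivity of about 20 or more gives eP≈90%”.

    left-handed substrate ⇌ right-handed substrate (k = 0.0180 /s)
    left-handed product ⇌ right-handed product (k = 0.00360 /s)
    coupling partner + catalyst + right-handed substrate → catalyst + right-handed product (k = 15000 /M²/s)
    precatalyst ⇌ catalyst (K = 2.30, k = 0.0540 /s)
    coupling partner + catalyst + left-handed substrate → catalyst + left-handed product (k = 2.00 × 10⁶ /M²/s)

The flask gives 87.4 % with excess 50.1 %, and keeps pace, at 108 % of the way. Carry the decay constant to the neighbour flask with 0.04 mol% of precatalyst: stretch the dating inversely with loading to 1.02 min and get an instant-exchange mark of 62.5 %; that neighbour flask gives 80.2 % of product with an excess of 53.6 %, which lies 8.9 percentage points below the mark.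

(The readings were generated by integration from invented constants; the scatter is artificial.)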